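**The problem**

The target 16 is (2S)-5,7-dimethoxy-2-(3,4,5-trimethoxyphenyl)chroman-4-one. Ring C (O1, C2, C3, C4, C4a, C8a) is a dihydropyranone fused through C4a–C8a to benzene ring A, which carries methoxyl at C5 and C7; ring B sits on C2. C2 is the only stereocentre, so nothing in the molecule can control it and it must come from a reagent or catalyst. It is also the weak point: O1 is β to the C4 ketone and, once ring A is aromatic, leaves as a phenoxide. Base (or hot acid) therefore opens ring C to the achiral chalcone and recloses it as the racemate, and the para-methoxyl of ring B makes ionisation at C2 easy as well. Every construction that closes ring C on a finished ring A makes C2 inside this labile array, on electrophiles that rings A and B deactivate by donation. The methyl ethers need no protection, but the one at C5 flanks the ketone and would be lost to strong chelating Lewis acids.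

The feature that opens another way is the oxygen pattern of ring A. O1 on C8a, OMe on C5 and OMe on C7 alternate around the ring, and the fusion bond C4a–C8a is at the same time the enol-ether double bond of a 2,3-dihydro-4H-pyran-4-one (C8a its β-carbon, C4a its α-carbon). C5–C8 with their two oxygens are thus a 1,1,3-trioxygenated butadiene of matching polarity, and a 2-aryl-2,3-dihydro-4H-pyran-4-one is the product of a dependable catalytic asymmetric reaction of aromatic aldehydes. The plan is therefore: stereocentre first, benzene ring last.

**Retrosynthesis**

16 ⇒ 15. The O–CH3 bond at C7 is cut. The diene used below delivers the C7 oxygen as a silyl ether, so the annulation ends at phenol 15. This hydroxyl is para to the ketone, acidic and not chelated (the C5 oxygen already arrives as OMe), so it can be methylated under neutral conditions that do not open ring C.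

15 ⇒ 7 + 11 (key disconnection). Ring A is cut at C4a–C5 and C8–C8a and taken back from the arene oxidation level. The precursors are the monocyclic sulfinyl dihydropyranone 7 (ring C with C2 already set) and the open-chain diene 11, which carries C5–C8 and both oxygens. Against the neighbouring cuts (O1–C2, C2–aryl, C4–C4a) this one does not touch C2 and creates the phenoxide leaving group only at the end, under neutral conditions. The forward reaction must add 11 across C5=C6 of 7 with the acetal carbon at C4a (cycloadduct 12), lose benzenesulfenic acid (13) and methanol (14), and give 15 after desilylation.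

7 ⇒ 6 ⇒ 4. The S–O bond and then the C5–S bond are cut. The sulfinyl group is a traceless activator: it makes the electron-rich C5=C6 bond a dienophile, and it is the leaving group that removes the C8a hydrogen. The annulation thus reaches the arene without an oxidant and without an intermediate that could aromatise by expelling O1 from C8a. Sulfide 6 comes from pyranone 4 by electrophilic sulfenylation at the nucleophilic α-carbon through adduct 5.

4 ⇒ 1 + 2. O1–C6 and C2–C3 of the pyranone are cut: a catalytic asymmetric hetero-Diels–Alder reaction of aldehyde 1 with siloxy diene 2, running through aldol adduct 3. Both partners are commercial, the C2–O bond is made from the aldehyde oxygen and never broken again, and the enantio-determining step is an addition to a free aldehyde.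

11 ⇒ 10 ⇒ 8 + 9. The O–Si bond and then the C2–C3 bond of the butadiene are cut, leading to the acyl ketene acetal 10 and on to 1,1-dimethoxyethene 8 and acetyl chloride 9. Two steps supply all four carbons and both oxygens of the new ring.

**Roads not taken**

Alternative 1: (the obvious route) cut O1–C2. Aldehyde 1 and commercial 1-(2-hydroxy-4,6-dimethoxyphenyl)ethanone give chalcone A1 by Claisen–Schmidt condensation; a catalytic asymmetric intramolecular oxa-Michael addition would then close ring C. It is shorter (two steps). Its flaw is mechanistic: the ring closure is an equilibrium whose reverse reaction is the racemisation path, and it runs under the same basic or bifunctional catalysis. The β-carbon of A1 is deactivated by the para-methoxyl of ring B and the carbonyl by two donor groups and a hydrogen-bonded phenol, so the catalyst must work slowly and close to equilibrium. High selectivity in this reaction type usually needs an extra acceptor at C3 that must then be removed with the labile centre in place, which costs the step advantage. In the chosen plan the C2–O bond is formed irreversibly on the aldehyde, and the phenoxide leaving group does not exist until step 6.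

Alternative 2: cut C2–aryl. 5,7-Dimethoxychromone A2 (from the same acetophenone with DMF dimethyl acetal, then acid) would take up (3,4,5-trimethoxyphenyl)boronic acid in an asymmetric conjugate addition, for example with Pd(OCOCF3)2 and a chiral pyridine-oxazoline ligand. This is the shortest route of all. Its weakness is structural: three oxygen donors (O1, 5-OMe, 7-OMe) feed the C4 carbonyl, so A2 is the least electrophilic kind of chromone, and the 5-OMe crowds the carbonyl. Slow insertion gives the electron-rich arylmetal time for protodeboronation, and the metal enolate of the product can expel the phenoxide, the same leak as above. The single stereocentre would rest on one ligand-controlled insertion into a reluctant acceptor. The chosen plan spends more steps to put that event on an aldehyde.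

Alternative 3: cut O1–C2 with inversion. An asymmetric aldol addition (or asymmetric reduction) would give the (R)-β-hydroxy ketone A3, and an intramolecular Mitsunobu reaction would close ring C with inversion to (S). This needs phenol protection and deprotection around the aldol step (four to five steps). The displacement takes place at a benzylic carbon bearing a para-methoxyaryl group, where the activated alcohol tends to ionise, so inversion is not secure. A3 also dehydrates readily to chalcone A1. In the chosen plan no bond to C2 is made or broken after step 1.

Key step: step 6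

Assumption: the titanium catalyst made from (S)-BINOL is taken to direct the diene to the Si face of the aryl aldehyde, which gives (S) at C2; if the sense proves opposite, the (R)-ligand is used and nothing else changes.

**Route**

Step 1
Reactants: 1 3,4,5-trimethoxybenzaldehyde; 2 trans-1-methoxy-3-(trimethylsilyloxy)buta-1,3-diene
Product: 4 (S)-2-(3,4,5-trimethoxyphenyl)-2,3-dihydro-4H-pyran-4-one, via silyl aldol adduct 3 (not isolated)
Conditions: (S)-BINOL (20 mol %), Ti(OiPr)4 (10 mol %), CF3CO2H (cat.), 4 Å MS, Et2O, −20 °C; then CF3CO2H, CH2Cl2, 0 °C
Reagents that add atoms: none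
Why: Catalytic asymmetric hetero-Diels–Alder reaction of the Mukaiyama aldol type: the chiral titanium BINOLate activates the aldehyde and the CH2 terminus of 2 adds to its Si face, which sets C2 as (S) in 3. Acid then closes the ring by oxa-Michael addition and loss of methanol; aromatic aldehydes are standard substrates.

Step 2
Reactants: 4 (S)-2-(3,4,5-trimethoxyphenyl)-2,3-dihydro-4H-pyran-4-one
Product: 6 (S)-5-(phenylthio)-2-(3,4,5-trimethoxyphenyl)-2,3-dihydro-4H-pyran-4-one, via chloro sulfide adduct 5 (not isolated)
Conditions: PhSCl (1.05 equiv), CH2Cl2, −78 °C; then Et3N, −78 to 0 °C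
Reagents that add atoms: benzenesulfenyl chloride, ClSc1ccccc1
Why: Electrophilic α-sulfenylation of an enone by addition–elimination: sulfur attacks the nucleophilic α-carbon C5 of the enol ether, chloride caps the oxocarbenium ion at C6 to give 5, and the now acidic C5–H is removed with loss of chloride. C2 is not involved.

Step 3
Reactants: 6 (S)-5-(phenylthio)-2-(3,4,5-trimethoxyphenyl)-2,3-dihydro-4H-pyran-4-one
Product: 7 (2S)-5-(phenylsulfinyl)-2-(3,4,5-trimethoxyphenyl)-2,3-dihydro-4H-pyran-4-one, mixture of the two configurations at sulfur
Conditions: mCPBA (1.0 equiv), CH2Cl2, −78 °C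
Reagents that add atoms: meta-chloroperoxybenzoic acid, O=C(OO)c1cccc(Cl)c1
Why: Sulfide-to-sulfoxide oxidation with one equivalent of peracid; at low temperature sulfur should react well before the acceptor-substituted enol ether or the arenes. The sulfur stereocentre forms without control and does not matter, because sulfur is expelled in step 6.

Step 4
Reactants: 8 1,1-dimethoxyethene; 9 acetyl chloride
Product: 10 4,4-dimethoxybut-3-en-2-one
Conditions: pyridine, Et2O, 0 °C to rt
Reagents that add atoms: none
Why: C-acylation of a ketene acetal: the nucleophilic CH2 of 8 attacks the acylating agent and the dialkoxycarbenium ion loses a proton to pyridine, giving the conjugated acyl ketene acetal.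

Step 5
Reactants: 10 4,4-dimethoxybut-3-en-2-one
Product: 11 1,1-dimethoxy-3-(trimethylsilyloxy)buta-1,3-diene
Conditions: Me3SiCl, Et3N, ZnCl2 (cat.), toluene, 40 °C
Reagents that add atoms: chlorotrimethylsilane, C[Si](C)(C)Cl
Why: Silyl enol ether formation from a methyl ketone under the standard amine/ZnCl2 conditions for 2-siloxy dienes. Only the methyl group can enolise, so a single diene should form.

Step 6
Reactants: 7 (2S)-5-(phenylsulfinyl)-2-(3,4,5-trimethoxyphenyl)-2,3-dihydro-4H-pyran-4-one; 11 1,1-dimethoxy-3-(trimethylsilyloxy)buta-1,3-diene
Product: 15 (S)-7-hydroxy-5-methoxy-2-(3,4,5-trimethoxyphenyl)chroman-4-one, via sulfinyl cycloadduct 12 (not isolated), via dienyl acetal 13 (not isolated), via aryl silyl ether 14 (not isolated)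
Conditions: 11 (3 equiv), toluene, 25 to 70 °C; then AcOH, THF/H2O, 25 °C
Reagents that add atoms: none
Why: Proposed new method: the closest known reaction type is the Diels–Alder/elimination benzannulation of 2-sulfinyl enones and halo- or sulfinylquinones with 1,1-dialkoxy-3-siloxybutadienes, which to my knowledge has not been shown on a 5-sulfinyl-2,3-dihydro-4H-pyran-4-one. The nucleophilic CH2 terminus of 11 attacks C6 of 7 (the β-carbon of the enone, oxocarbenium-like through O1) and the acetal carbon of 11 bonds to C5, which bears both acceptors; concerted or through a short-lived zwitterion, this intermolecular (4+2) addition closes ring A as a cyclohexene by forming C8–C8a and C4a–C5 (12). The matched polarisation of the two partners fixes the regiochemistry, so the acetal carbon ends next to C4a and the oxygens at C5 and C7. Addition to the cis ring alkene puts sulfur on C4a and hydrogen on C8a on the same face, so the sulfoxide leaves by thermal syn elimination with the only β-hydrogen available and restores C4a=C8a (13). 13 is a cyclohexa-1,4-diene with an allylic acetal and aromatises by 1,4-loss of methanol to 14, whose silyl ether is cleaved in the mild acid work-up. The stereocentres formed at C4a and C8a (and the one at sulfur) are erased, so no facial selectivity is needed; C2 is untouched and no base is present. The selectivity that the step needs is loss of sulfur with the C8a hydrogen in preference to loss of O1 from C8a: 12 has no enolisable hydrogen next to C8a while C7 is a silyl enol ether, and after sulfoxide loss C8a is sp2.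

Step 7
Reactants: 15 (S)-7-hydroxy-5-methoxy-2-(3,4,5-trimethoxyphenyl)chroman-4-one
Product: 16 (S)-5,7-dimethoxy-2-(3,4,5-trimethoxyphenyl)chroman-4-one (CNP0348225.1)
Conditions: MeOH, PPh3, DIAD, THF, 0 °C to rt
Reagents that add atoms: methanol, CO
Why: Mitsunobu O-methylation of an acidic, unchelated phenol (para to the ketone) under essentially neutral conditions. No free base is present that could enolise C3 and open ring C, so the C2 configuration should be kept.

**Compound list**

1 | 3,4,5-trimethoxybenzaldehyde | COc1cc(C=O)cc(OC)c1OC | starting material
2 | trans-1-methoxy-3-(trimethylsilyloxy)buta-1,3-diene | CO/C=C/C(=C)O[Si](C)(C)C | starting material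
3 | (S,E)-1-methoxy-5-(3,4,5-trimethoxyphenyl)-5-(trimethylsilyloxy)pent-1-en-3-one | C[Si](C)(C)O[C@H](c1cc(OC)c(OC)c(OC)c1)CC(=O)/C=C/OC | intermediate
4 | (S)-2-(3,4,5-trimethoxyphenyl)-2,3-dihydro-4H-pyran-4-one | O=C1C=CO[C@H](c2cc(OC)c(OC)c(OC)c2)C1 | intermediate
5 | (2S)-6-chloro-5-(phenylthio)-2-(3,4,5-trimethoxyphenyl)tetrahydro-4H-pyran-4-one (C5 and C6 undefined) | O=C1C[C@@H](c2cc(OC)c(OC)c(OC)c2)OC(Cl)C1Sc3ccccc3 | intermediate
6 | (S)-5-(phenylthio)-2-(3,4,5-trimethoxyphenyl)-2,3-dihydro-4H-pyran-4-one | O=C1C[C@@H](c2cc(OC)c(OC)c(OC)c2)OC=C1Sc3ccccc3 | intermediate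
7 | (2S)-5-(phenylsulfinyl)-2-(3,4,5-trimethoxyphenyl)-2,3-dihydro-4H-pyran-4-one (both configurations at sulfur) | O=C1C[C@@H](c2cc(OC)c(OC)c(OC)c2)OC=C1S(=O)c3ccccc3 | intermediate
8 | 1,1-dimethoxyethene | C=C(OC)OC | starting material
9 | acetyl chloride | CC(=O)Cl | starting material
10 | 4,4-dimethoxybut-3-en-2-one | CC(=O)C=C(OC)OC | intermediate
11 | 1,1-dimethoxy-3-(trimethylsilyloxy)buta-1,3-diene | C=C(O[Si](C)(C)C)C=C(OC)OC | intermediate
12 | (2S)-5,5-dimethoxy-4a-(phenylsulfinyl)-2-(3,4,5-trimethoxyphenyl)-7-(trimethylsilyloxy)-2,3,4a,5,8,8a-hexahydro-4H-chromen-4-one (cis ring fusion; C4a, C8a and sulfur undefined) | O=C1C[C@@H](c3cc(OC)c(OC)c(OC)c3)OC2CC(O[Si](C)(C)C)=CC(OC)(OC)C12S(=O)c4ccccc4 | intermediate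
13 | (S)-5,5-dimethoxy-2-(3,4,5-trimethoxyphenyl)-7-(trimethylsilyloxy)-2,3,5,8-tetrahydro-4H-chromen-4-one | O=C1C[C@@H](c3cc(OC)c(OC)c(OC)c3)OC2=C1C(OC)(OC)C=C(O[Si](C)(C)C)C2 | intermediate
14 | (S)-5-methoxy-2-(3,4,5-trimethoxyphenyl)-7-(trimethylsilyloxy)chroman-4-one | COc1cc(O[Si](C)(C)C)cc2c1C(=O)C[C@@H](c1cc(OC)c(OC)c(OC)c1)O2 | intermediate
15 | (S)-7-hydroxy-5-methoxy-2-(3,4,5-trimethoxyphenyl)chroman-4-one | COc1cc(O)cc2c1C(=O)C[C@@H](c1cc(OC)c(OC)c(OC)c1)O2 | intermediate
16 | (S)-5,7-dimethoxy-2-(3,4,5-trimethoxyphenyl)chroman-4-one | COc1cc(OC)c2c(c1)O[C@H](c1cc(OC)c(OC)c(OC)c1)CC2=O | target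

**Step count and risks**

Total step count: 7. Longest linear sequence: 5 steps (steps 1, 2, 3, 6, 7); steps 4 and 5 form the two-step diene branch.

Step 6 (key step, proposed new method). The most likely failures are two. The addition may stop after the first C–C bond (conjugate addition with silyl transfer and no ring closure). Or the sulfinyl enone may be too weak an electrophile because O1 donates into C6, so that the diene is consumed by the sulfenic acid or by slow decomposition before it reacts. The fallback uses known chemistry and gives up the ring-A-last plan. It sets out from 1: Claisen–Schmidt condensation with commercial 1-(2-hydroxy-4,6-dimethoxyphenyl)ethanone (KOH, EtOH) gives the chalcone (E)-1-(2-hydroxy-4,6-dimethoxyphenyl)-3-(3,4,5-trimethoxyphenyl)prop-2-en-1-one F1 (the compound A1). A catalytic asymmetric intramolecular oxa-Michael addition (bifunctional cinchona-thiourea catalyst, toluene) then returns to the route at the target 16, with enantiomeric enrichment by crystallisation or chiral chromatography as required.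

Step 2. Sulfenylation may go astray by electrophilic attack on the electron-rich trimethoxyphenyl ring, or by acid-induced opening of the pyranone before the elimination is complete. The fallback separates halogenation from C–S bond formation. It sets out from 4: α-iodination of the enone (I2, pyridine, CH2Cl2) gives (S)-5-iodo-2-(3,4,5-trimethoxyphenyl)-2,3-dihydro-4H-pyran-4-one F2, and palladium-catalysed C–S coupling with thiophenol (Pd2(dba)3, Xantphos, iPr2NEt, dioxane) comes back to the route at 6.

Step 4. Acetyl chloride and the amine may form ketene, which adds to 8 in a (2+2) sense, and double acylation or acid-induced polymerisation of the ketene acetal may compete. The fallback builds the same carbon chain from the halide side. It sets out from 9: addition to 1,1-dichloroethene (AlCl3, CH2Cl2) gives 4,4,4-trichlorobutan-2-one F3, which loses hydrogen chloride on distillation to 4,4-dichlorobut-3-en-2-one F4. Twofold addition–elimination with NaOMe in MeOH comes back to the route at 10.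

Step 1. The electron-rich aldehyde is a weak electrophile, so an uncatalysed background aldol addition may erode the enantioselectivity, and the sense of induction rests on the assumption above. The fallback replaces catalyst control by a stoichiometric chiral reagent and builds the pyranone stepwise. It sets out from 1: allylboration with (−)-B-allyldiisopinocampheylborane (Et2O, −78 °C; then NaOH, H2O2) gives (S)-1-(3,4,5-trimethoxyphenyl)but-3-en-1-ol F5. Wacker oxidation (PdCl2, CuCl, O2, DMF/H2O) gives (S)-4-hydroxy-4-(3,4,5-trimethoxyphenyl)butan-2-one F6. Formylation of its dianion (LDA, 2.2 equiv, THF, −78 °C; then 2,2,2-trifluoroethyl formate) gives (S)-5-hydroxy-3-oxo-5-(3,4,5-trimethoxyphenyl)pentanal F7. Acid-catalysed cyclodehydration (CF3CO2H, CH2Cl2) comes back to the route at 4.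

**Further compounds**

F1 | step 6 | (E)-1-(2-hydroxy-4,6-dimethoxyphenyl)-3-(3,4,5-trimethoxyphenyl)prop-2-en-1-one | COc1cc(O)c(C(=O)/C=C/c2cc(OC)c(OC)c(OC)c2)c(OC)c1
F2 | step 2 | (S)-5-iodo-2-(3,4,5-trimethoxyphenyl)-2,3-dihydro-4H-pyran-4-one | O=C1C[C@@H](c2cc(OC)c(OC)c(OC)c2)OC=C1I
F3 | step 4 | 4,4,4-trichlorobutan-2-one | CC(=O)CC(Cl)(Cl)Cl
F4 | step 4 | 4,4-dichlorobut-3-en-2-one | CC(=O)C=C(Cl)Cl
F5 | step 1 | (S)-1-(3,4,5-trimethoxyphenyl)but-3-en-1-ol | C=CC[C@H](O)c1cc(OC)c(OC)c(OC)c1
F6 | step 1 | (S)-4-hydroxy-4-(3,4,5-trimethoxyphenyl)butan-2-one | CC(=O)C[C@H](O)c1cc(OC)c(OC)c(OC)c1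
F7 | step 1 | (S)-5-hydroxy-3-oxo-5-(3,4,5-trimethoxyphenyl)pentanal | O=CCC(=O)C[C@H](O)c1cc(OC)c(OC)c(OC)c1
A1 | alternative 1 | (E)-1-(2-hydroxy-4,6-dimethoxyphenyl)-3-(3,4,5-trimethoxyphenyl)prop-2-en-1-one | COc1cc(O)c(C(=O)/C=C/c2cc(OC)c(OC)c(OC)c2)c(OC)c1
A2 | alternative 2 | 5,7-dimethoxy-4H-chromen-4-one | COc1cc(OC)c2c(c1)OC=CC2=O
A3 | alternative 3 | (R)-3-hydroxy-1-(2-hydroxy-4,6-dimethoxyphenyl)-3-(3,4,5-trimethoxyphenyl)propan-1-one | COc1cc(O)c(C(=O)C[C@@H](O)c2cc(OC)c(OC)c(OC)c2)c(OC)c1
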